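**Plan**
- Retrosynthesis: remove the two silyl groups; open the pyran ring at O1–C2 and C4–C4a, back to an aryl 1,1-dimethylpropargyl ether (a phenol plus 3-chloro-3-methylbut-1-yne); cut ring A at C6–C7 and C4a–C5 into an ethynyl ketone and 1,1-dimethoxy-3-(trimethylsilyloxy)buta-1,3-diene; cut the ynone at its alkynyl–carbonyl bond back to a lactic Weinreb amide from L-tyrosine.
- Forward order: the chain first (ring B, the 4-hydroxyphenyl ring, comes with tyrosine), then ring A by Diels–Alder benzannulation, then the pyran ring by propargyl Claisen shift and oxa-6π closure, then desilylation.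
- Enabling feature: ring A has the acyl carbon on C6, OMe on the adjacent C7 and the pyran oxygen on C8a, para to C6. This is the 2-alkoxy-4-hydroxyaryl ketone pattern that this diene imprints on an acetylenic ketone: the alkyne carbons become C5 and C6, the diene carbons C7, C8, C8a and C4a.
- Stereochemistry: the only stereocentre (S, the carbinol carbon next to the ketone) is Cα of L-tyrosine, carried through diazotization with net retention and never enolized afterwards.

Key step: step 8

Notation and assumption: TBS = tert-butyldimethylsilyl, TMS = trimethylsilyl. The aryl TMS ether formed in step 8 is assumed to hydrolyse on the dilute-acid work-up while both TBS ethers survive it.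

**Step 1**
Reactants: 1 L-tyrosine
Product: 4 (S)-2-hydroxy-3-(4-hydroxyphenyl)propanoic acid, via diazonium carboxylate 2 (not isolated), via α-lactone 3 (not isolated)
Conditions: NaNO2, 1 M H2SO4 (aq), 0 °C → rt
Reagents that add atoms: water, O
Why: Diazotization of the α-amino acid (van Slyke-type deamination) should go with net retention, because the neighbouring carboxylate expels N2 from diazonium 2 with inversion to α-lactone 3 and water reopens it at the same carbon with a second inversion, so the S centre of tyrosine becomes the S carbinol centre.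

**Step 2**
Reactants: 4 (S)-2-hydroxy-3-(4-hydroxyphenyl)propanoic acid
Product: 5 methyl (S)-2-hydroxy-3-(4-hydroxyphenyl)propanoate
Conditions: MeOH, H2SO4 (cat.), reflux
Reagents that add atoms: methanol, CO
Why: Fischer esterification under acid catalysis does not touch the carbinol centre and leaves the phenol free.

**Step 3**
Reactants: 5 methyl (S)-2-hydroxy-3-(4-hydroxyphenyl)propanoate
Product: 6 methyl (S)-2-(TBSO)-3-[4-(TBSO)phenyl]propanoate
Conditions: TBSCl, imidazole, DMF, rt
Reagents that add atoms: tert-butyldimethylsilyl chloride, CC(C)(C)[Si](C)(C)Cl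
Why: Imidazole-promoted silyl ether formation on the phenol and the secondary alcohol masks both acidic hydroxyls before the organomagnesium steps.

**Step 4**
Reactants: 6 methyl (S)-2-(TBSO)-3-[4-(TBSO)phenyl]propanoate
Product: 7 (S)-2-(TBSO)-3-[4-(TBSO)phenyl]-N-methoxy-N-methylpropanamide
Conditions: MeNHOMe·HCl, iPrMgCl, THF, −20 → 0 °C
Reagents that add atoms: N,O-dimethylhydroxylamine hydrochloride, CNOC.Cl
Why: Aminolysis of the methyl ester by the chloromagnesium amide made in the flask (Weinreb amide formation) should be faster at −20 °C than deprotonation next to the ester, so the silyloxy-bearing centre is kept.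

**Step 5**
Reactants: 7 (S)-2-(TBSO)-3-[4-(TBSO)phenyl]-N-methoxy-N-methylpropanamide; 8 ethynylmagnesium bromide
Product: 10 (S)-4-(TBSO)-5-[4-(TBSO)phenyl]pent-1-yn-3-one, via magnesium hemiaminal 9 (not isolated)
Conditions: THF, 0 °C; then inverse quench into aq NaHSO4, 0 °C
Reagents that add atoms: none
Why: In this Weinreb ketone synthesis the chelated magnesium hemiaminal 9 should persist until work-up so that only one alkynyl group adds, and the inverse acidic quench protonates the released N,O-dimethylhydroxylamine before it can add to the ynone, the α-silyloxy centre never being deprotonated.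

**Step 6**
Reactants: 11 1,1-dimethoxyethene; 12 acetyl chloride
Product: 13 4,4-dimethoxybut-3-en-2-one
Conditions: Et3N, Et2O, 0 °C → rt
Reagents that add atoms: none
Why: C-Acylation of the nucleophilic ketene acetal by the acid chloride, followed by loss of HCl to the amine, is the classical acylation of ketene acetals and should give the push–pull enone.

**Step 7**
Reactants: 13 4,4-dimethoxybut-3-en-2-one
Product: 15 1,1-dimethoxy-3-(trimethylsilyloxy)buta-1,3-diene, via lithium dienolate 14 (not isolated)
Conditions: LiN(iPr)2, THF, −78 °C; TMSCl, −78 °C → rt; non-aqueous work-up, distillation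
Reagents that add atoms: chlorotrimethylsilane, C[Si](C)(C)Cl
Why: Kinetic deprotonation of the methyl ketone and O-silylation of dienolate 14 is standard silyl enol ether formation and should give the electron-rich diene without touching the ketene acetal.

**Step 8**
Reactants: 10 (S)-4-(TBSO)-5-[4-(TBSO)phenyl]pent-1-yn-3-one; 15 1,1-dimethoxy-3-(trimethylsilyloxy)buta-1,3-diene
Product: 18 (S)-2-(TBSO)-3-[4-(TBSO)phenyl]-1-(4-hydroxy-2-methoxyphenyl)propan-1-one, via cyclohexa-1,4-diene adduct 16 (not isolated), via aryl trimethylsilyl ether 17 (not isolated)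
Conditions: 15 (excess), toluene, rt → 80 °C; then 0.1 M HCl, THF, 0 °C
Reagents that add atoms: none
Why: Diene 15 is donor-polarized by its ketene-acetal and silyl enol ether oxygens, so its CH2 terminus should bond to the terminal alkyne carbon of ynone 10 and its acetal carbon to the carbonyl-bearing alkyne carbon in a concerted, asynchronous thermal [4+2] cycloaddition that closes the six-membered carbocycle of ring A (both ring bonds, C4a–C5 and C6–C7, in one intermolecular event) as adduct 16. 1,4-Elimination of methanol from the acetal carbon and the doubly allylic CH2 then aromatizes 16 to aryl silyl ether 17, and dilute acid frees the para phenol 18. The closest known reaction type is the Diels–Alder benzannulation of 1,1-dialkoxy-3-silyloxybutadienes with acetylenic ketones and esters, which gives 4-hydroxy-2-alkoxyaryl carbonyl compounds. No stereocentre is created, and the existing α-silyloxy centre should survive because the medium is thermal and neutral and that carbon is never enolized. The selectivity needed is regiochemical (OMe ortho and OH para to the acyl group), and it is secured by the matched polarization of the two partners, the reverse orientation being electronically mismatched.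

**Step 9**
Reactants: 18 (S)-2-(TBSO)-3-[4-(TBSO)phenyl]-1-(4-hydroxy-2-methoxyphenyl)propan-1-one; 19 3-chloro-3-methylbut-1-yne
Product: 20 (S)-2-(TBSO)-3-[4-(TBSO)phenyl]-1-[2-methoxy-4-(2-methylbut-3-yn-2-yloxy)phenyl]propan-1-one
Conditions: DBU, CuCl2 (cat.), dry MeCN, 0 °C
Reagents that add atoms: none
Why: In this copper-catalysed propargylic etherification (Godfrey conditions) the acyl-acidified phenol is deprotonated by DBU and its phenoxide should capture the copper-activated tertiary propargylic electrophile at oxygen, while the cold anhydrous medium leaves the aryl silyl ether and the α-silyloxy ketone untouched.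

**Step 10**
Reactants: 20 (S)-2-(TBSO)-3-[4-(TBSO)phenyl]-1-[2-methoxy-4-(2-methylbut-3-yn-2-yloxy)phenyl]propan-1-one
Product: 23 (S)-2-(TBSO)-3-[4-(TBSO)phenyl]-1-(7-methoxy-2,2-dimethyl-2H-chromen-6-yl)propan-1-one, via allenylphenol 21 (not isolated), via ortho-quinone methide 22 (not isolated)
Conditions: o-xylene, 140 °C
Reagents that add atoms: none
Why: In this aromatic propargyl Claisen rearrangement the [3,3] shift should go to the unhindered ortho carbon para to OMe (the other ortho carbon is flanked by both oxygens and no hydroxyl–carbonyl chelate fixes the bond alternation), after which tautomerization gives allenylphenol 21, a 1,5-hydrogen shift gives ortho-quinone methide 22 and oxa-6π electrocyclization closes the pyran ring, a cascade that is standard for aryl 1,1-dimethylpropargyl ethers.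

**Step 11**
Reactants: 23 (S)-2-(TBSO)-3-[4-(TBSO)phenyl]-1-(7-methoxy-2,2-dimethyl-2H-chromen-6-yl)propan-1-one
Product: 24 Lespeflorin C7, (S)-2-hydroxy-3-(4-hydroxyphenyl)-1-(7-methoxy-2,2-dimethyl-2H-chromen-6-yl)propan-1-one
Conditions: HF·pyridine, pyridine, THF, 0 °C → rt
Reagents that add atoms: none
Why: Fluoride-driven cleavage of both silyl ethers (Si–F bond formation) in a pyridine-buffered medium should neither enolize the α-hydroxy ketone nor add to the chromene double bond, so the S centre and the pyran ring are kept.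

**Compound list**
1 | L-tyrosine, (S)-2-amino-3-(4-hydroxyphenyl)propanoic acid | N[C@@H](Cc1ccc(O)cc1)C(=O)O | starting material
2 | (S)-1-carboxylato-2-(4-hydroxyphenyl)ethanediazonium (diazonium carboxylate) | N#[N+][C@@H](Cc1ccc(O)cc1)C(=O)[O-] | intermediate (not isolated)
3 | (R)-3-(4-hydroxybenzyl)oxiran-2-one (α-lactone) | O1[C@H](Cc2ccc(O)cc2)C1=O | intermediate (not isolated)
4 | (S)-2-hydroxy-3-(4-hydroxyphenyl)propanoic acid | O[C@@H](Cc1ccc(O)cc1)C(=O)O | intermediate
5 | methyl (S)-2-hydroxy-3-(4-hydroxyphenyl)propanoate | COC(=O)[C@@H](O)Cc1ccc(O)cc1 | intermediate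
6 | methyl (S)-2-(tert-butyldimethylsilyloxy)-3-[4-(tert-butyldimethylsilyloxy)phenyl]propanoate | COC(=O)[C@@H](O[Si](C)(C)C(C)(C)C)Cc1ccc(O[Si](C)(C)C(C)(C)C)cc1 | intermediate
7 | (S)-2-(tert-butyldimethylsilyloxy)-3-[4-(tert-butyldimethylsilyloxy)phenyl]-N-methoxy-N-methylpropanamide | CON(C)C(=O)[C@@H](O[Si](C)(C)C(C)(C)C)Cc1ccc(O[Si](C)(C)C(C)(C)C)cc1 | intermediate
8 | ethynylmagnesium bromide | C#C[Mg]Br | starting material
9 | bromomagnesium (4S)-4-(tert-butyldimethylsilyloxy)-5-[4-(tert-butyldimethylsilyloxy)phenyl]-3-[methoxy(methyl)amino]pent-1-yn-3-olate (configuration at C3 not defined) | C#CC(O[Mg]Br)(N(C)OC)[C@@H](O[Si](C)(C)C(C)(C)C)Cc1ccc(O[Si](C)(C)C(C)(C)C)cc1 | intermediate (not isolated)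
10 | (S)-4-(tert-butyldimethylsilyloxy)-5-[4-(tert-butyldimethylsilyloxy)phenyl]pent-1-yn-3-one | C#CC(=O)[C@@H](O[Si](C)(C)C(C)(C)C)Cc1ccc(O[Si](C)(C)C(C)(C)C)cc1 | intermediate
11 | 1,1-dimethoxyethene | COC(=C)OC | starting material
12 | acetyl chloride | CC(=O)Cl | starting material
13 | 4,4-dimethoxybut-3-en-2-one | CC(=O)C=C(OC)OC | intermediate
14 | lithium 4,4-dimethoxybuta-1,3-dien-2-olate | [Li]OC(=C)C=C(OC)OC | intermediate (not isolated)
15 | 1,1-dimethoxy-3-(trimethylsilyloxy)buta-1,3-diene | COC(OC)=CC(=C)O[Si](C)(C)C | intermediate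
16 | (S)-2-(tert-butyldimethylsilyloxy)-3-[4-(tert-butyldimethylsilyloxy)phenyl]-1-[6,6-dimethoxy-4-(trimethylsilyloxy)cyclohexa-1,4-dien-1-yl]propan-1-one | COC1(OC)C=C(O[Si](C)(C)C)CC=C1C(=O)[C@@H](O[Si](C)(C)C(C)(C)C)Cc1ccc(O[Si](C)(C)C(C)(C)C)cc1 | intermediate (not isolated)
17 | (S)-2-(tert-butyldimethylsilyloxy)-3-[4-(tert-butyldimethylsilyloxy)phenyl]-1-[2-methoxy-4-(trimethylsilyloxy)phenyl]propan-1-one | COc1cc(O[Si](C)(C)C)ccc1C(=O)[C@@H](O[Si](C)(C)C(C)(C)C)Cc1ccc(O[Si](C)(C)C(C)(C)C)cc1 | intermediate (not isolated)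
18 | (S)-2-(tert-butyldimethylsilyloxy)-3-[4-(tert-butyldimethylsilyloxy)phenyl]-1-(4-hydroxy-2-methoxyphenyl)propan-1-one | COc1cc(O)ccc1C(=O)[C@@H](O[Si](C)(C)C(C)(C)C)Cc1ccc(O[Si](C)(C)C(C)(C)C)cc1 | intermediate
19 | 3-chloro-3-methylbut-1-yne | CC(C)(Cl)C#C | starting material
20 | (S)-2-(tert-butyldimethylsilyloxy)-3-[4-(tert-butyldimethylsilyloxy)phenyl]-1-[2-methoxy-4-(2-methylbut-3-yn-2-yloxy)phenyl]propan-1-one | COc1cc(OC(C)(C)C#C)ccc1C(=O)[C@@H](O[Si](C)(C)C(C)(C)C)Cc1ccc(O[Si](C)(C)C(C)(C)C)cc1 | intermediate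
21 | (S)-2-(tert-butyldimethylsilyloxy)-3-[4-(tert-butyldimethylsilyloxy)phenyl]-1-[4-hydroxy-2-methoxy-5-(3-methylbuta-1,2-dien-1-yl)phenyl]propan-1-one | COc1cc(O)c(C=C=C(C)C)cc1C(=O)[C@@H](O[Si](C)(C)C(C)(C)C)Cc1ccc(O[Si](C)(C)C(C)(C)C)cc1 | intermediate (not isolated)
22 | (S)-2-(tert-butyldimethylsilyloxy)-3-[4-(tert-butyldimethylsilyloxy)phenyl]-1-[6-methoxy-3-(3-methylbut-2-en-1-ylidene)-4-oxocyclohexa-1,5-dien-1-yl]propan-1-one | COC1=CC(=O)C(=CC=C(C)C)C=C1C(=O)[C@@H](O[Si](C)(C)C(C)(C)C)Cc1ccc(O[Si](C)(C)C(C)(C)C)cc1 | intermediate (not isolated)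
23 | (S)-2-(tert-butyldimethylsilyloxy)-3-[4-(tert-butyldimethylsilyloxy)phenyl]-1-(7-methoxy-2,2-dimethyl-2H-chromen-6-yl)propan-1-one | COc1cc2c(cc1C(=O)[C@@H](O[Si](C)(C)C(C)(C)C)Cc1ccc(O[Si](C)(C)C(C)(C)C)cc1)C=CC(C)(C)O2 | intermediate
24 | Lespeflorin C7, (S)-2-hydroxy-3-(4-hydroxyphenyl)-1-(7-methoxy-2,2-dimethyl-2H-chromen-6-yl)propan-1-one | COc1cc2c(cc1C(=O)[C@@H](O)Cc1ccc(O)cc1)C=CC(C)(C)O2 | target

**Step count**
Total: 11 steps. Longest linear sequence: 9 steps (steps 1–5 and 8–11); steps 6 and 7 make the diene in a side branch.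

**Steps most likely to fail**

Step 8 (key step). The moisture-sensitive ketene-acetal diene may hydrolyse or oligomerize before it adds, the methanol released on aromatization may add in conjugate fashion to unreacted ynone, or the adduct may stall before aromatization. The fallback forms the aryl–carbonyl bond instead of building the ring; it sets out from Weinreb amide 7 and comes back at phenol 18. Commercial 4-bromo-3-methoxyphenol would be O-allylated (allyl bromide, K2CO3, acetone) to 1-(allyloxy)-4-bromo-3-methoxybenzene F1. Bromine–lithium exchange (n-BuLi, THF, −78 °C) would give [4-(allyloxy)-2-methoxyphenyl]lithium F2, which amide 7 should acylate to (S)-1-[4-(allyloxy)-2-methoxyphenyl]-2-(TBSO)-3-[4-(TBSO)phenyl]propan-1-one F3. Deallylation with Pd(PPh3)4 (zerovalent palladium) and morpholine in THF would then give 18.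

Step 10. The [3,3] shift may go to the ortho carbon between the two ring oxygens and lead to the angular 5-methoxy chromene, or prolonged heating may erode the α-silyloxy ketone. The fallback fixes the ring position by electrophilic substitution; it sets out from phenol 18 and comes back at chromene 23. Iodination (N-iodosuccinimide, TsOH cat., MeCN, 0 °C) ortho to the hydroxyl and para to OMe would give (S)-2-(TBSO)-3-[4-(TBSO)phenyl]-1-(4-hydroxy-5-iodo-2-methoxyphenyl)propan-1-one F4, whose substitution pattern can be checked at this simple stage. Heck coupling with 2-methylbut-3-en-2-ol (Pd(OAc)2, NaHCO3, Bu4NCl, DMF, 60 °C) would give (S,E)-2-(TBSO)-3-[4-(TBSO)phenyl]-1-[4-hydroxy-5-(3-hydroxy-3-methylbut-1-en-1-yl)-2-methoxyphenyl]propan-1-one F5. Acid-catalysed cyclodehydration (pyridinium p-toluenesulfonate, toluene, 60 °C) through the allylic cation should then close the pyran ring to 23.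

Step 9. DBU may strip the aryl silyl ether or epimerize the centre next to the ketone, and the acyl-deactivated phenoxide may capture the tertiary propargylic electrophile only slowly. The fallback makes the ether under neutral palladium catalysis and reaches the chromene by oxidation; it sets out from phenol 18 and comes back at chromene 23. Allylic etherification with methyl 2-methylbut-3-en-2-yl carbonate and Pd(PPh3)4 (THF, 0 °C → rt) would give the tertiary ether (S)-2-(TBSO)-3-[4-(TBSO)phenyl]-1-[2-methoxy-4-(2-methylbut-3-en-2-yloxy)phenyl]propan-1-one F6. Aromatic Claisen rearrangement (toluene, 110 °C) would give the ortho-prenyl phenol (S)-2-(TBSO)-3-[4-(TBSO)phenyl]-1-[4-hydroxy-2-methoxy-5-(3-methylbut-2-en-1-yl)phenyl]propan-1-one F7. Dehydrogenative cyclization with DDQ (benzene, 80 °C) should then give 23.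

**Further compounds**
F1 | step 8 | 1-(allyloxy)-4-bromo-3-methoxybenzene | C=CCOc1ccc(Br)c(OC)c1
F2 | step 8 | [4-(allyloxy)-2-methoxyphenyl]lithium | [Li]c1ccc(OCC=C)cc1OC
F3 | step 8 | (S)-1-[4-(allyloxy)-2-methoxyphenyl]-2-(tert-butyldimethylsilyloxy)-3-[4-(tert-butyldimethylsilyloxy)phenyl]propan-1-one | COc1cc(OCC=C)ccc1C(=O)[C@@H](O[Si](C)(C)C(C)(C)C)Cc1ccc(O[Si](C)(C)C(C)(C)C)cc1
F4 | step 10 | (S)-2-(tert-butyldimethylsilyloxy)-3-[4-(tert-butyldimethylsilyloxy)phenyl]-1-(4-hydroxy-5-iodo-2-methoxyphenyl)propan-1-one | COc1cc(O)c(I)cc1C(=O)[C@@H](O[Si](C)(C)C(C)(C)C)Cc1ccc(O[Si](C)(C)C(C)(C)C)cc1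
F5 | step 10 | (S,E)-2-(tert-butyldimethylsilyloxy)-3-[4-(tert-butyldimethylsilyloxy)phenyl]-1-[4-hydroxy-5-(3-hydroxy-3-methylbut-1-en-1-yl)-2-methoxyphenyl]propan-1-one | COc1cc(O)c(/C=C/C(C)(C)O)cc1C(=O)[C@@H](O[Si](C)(C)C(C)(C)C)Cc1ccc(O[Si](C)(C)C(C)(C)C)cc1
F6 | step 9 | (S)-2-(tert-butyldimethylsilyloxy)-3-[4-(tert-butyldimethylsilyloxy)phenyl]-1-[2-methoxy-4-(2-methylbut-3-en-2-yloxy)phenyl]propan-1-one | COc1cc(OC(C)(C)C=C)ccc1C(=O)[C@@H](O[Si](C)(C)C(C)(C)C)Cc1ccc(O[Si](C)(C)C(C)(C)C)cc1
F7 | step 9 | (S)-2-(tert-butyldimethylsilyloxy)-3-[4-(tert-butyldimethylsilyloxy)phenyl]-1-[4-hydroxy-2-methoxy-5-(3-methylbut-2-en-1-yl)phenyl]propan-1-one | COc1cc(O)c(CC=C(C)C)cc1C(=O)[C@@H](O[Si](C)(C)C(C)(C)C)Cc1ccc(O[Si](C)(C)C(C)(C)C)cc1
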